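The route rests on cutting C13–C14, the bond between the ethylene bridge (C12–C13) and the tetrasubstituted C14=C15 alkene of the cyclohexene ring (squalene numbering; oxepane O1–C7, cyclohexane C6–C11). Because C14 sits between quaternary C19 and methyl-bearing C15, it is the carbonyl carbon of a ketone with a single possible enol triflate, and C13 is the terminus of a C11 vinyl group. One operation, 9-BBN hydroboration then B-alkyl Suzuki–Miyaura coupling, joins the sixteen-carbon vinyl perhydrobenzoxepine (from a diepoxide oxa/carbacyclization cascade) to the fourteen-carbon enol triflate (from desymmetrised 2-methylcyclohexane-1,3-dione). The hydroperoxide is installed last by SN2 inversion at C22.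

Key step: step 14

Remark (numbering): C2 = CMe2 of the oxepane, C3 = CH–O, C6 = quaternary ring-fusion carbon, C7 = CH–O ring fusion, C10 = C(CH3)OH, C11 = CH bearing the bridge, C12–C13 = bridge, C14=C15 = ring alkene, C18 = CH–OH, C19 = quaternary carbon, C22 = CH–OOH, C23/C24 = isopropenyl; the target is (3S,6S,7S,10R,11S,18R,19S,22S).

Remark (assumption): both enantiomers of the fructose-derived Shi ketone are taken as purchasable catalysts. Their facial preference is taken as (R)/(R,R) epoxides from the D-fructose-derived ketone and (S)/(S,S) from the L-fructose-derived one; that ketone enantiomer is used which delivers the stated epoxide.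

**Western fragment**

Step 1
Reactants: 1 geranyl bromide [(2E)-1-bromo-3,7-dimethylocta-2,6-diene]; 2 N-methoxy-N-methylacetamide
Product: 3 (4E)-N-methoxy-N,5,9-trimethyldeca-4,8-dienamide
Conditions: 2, LiN(iPr)2, THF, −78 °C; then 1, DMPU, −78 → −20 °C
Reagents that add atoms: none
Why: The lithium enolate of the Weinreb acetamide should alkylate the primary allylic bromide at its α-carbon (SN2 enolate alkylation) with the (E)-alkene untouched, giving C9/C10 at the acyl oxidation level needed in step 3.

Step 2
Reactants: 3 (4E)-N-methoxy-N,5,9-trimethyldeca-4,8-dienamide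
Product: 4 3-[(2S,3S)-3-{2-[(2S)-3,3-dimethyloxiran-2-yl]ethyl}-3-methyloxiran-2-yl]-N-methoxy-N-methylpropanamide
Conditions: L-fructose-derived Shi ketone (0.6 equiv), Oxone (2KHSO5·KHSO4·K2SO4), K2CO3, Bu4NHSO4, Na2B4O7/Na2EDTA buffer, MeCN–CH2(OMe)2, 0 °C
Reagents that add atoms: potassium peroxymonosulfate (active part of Oxone), [K+].[O-]S(=O)(=O)OO
Why: Shi asymmetric epoxidation should convert both electron-rich trisubstituted alkenes through the spiro transition state of the chiral dioxirane, each under independent reagent control, setting C3 (S), C6 (S) and C7 (S).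

Step 3
Reactants: 4 diepoxy Weinreb amide
Product: 5 1-[(2S,3S)-3-{2-[(2S)-3,3-dimethyloxiran-2-yl]ethyl}-3-methyloxiran-2-yl]hex-5-en-3-one
Conditions: CH2=CHCH2MgBr, THF, −78 °C; cold aq. NH4Cl
Reagents that add atoms: allylmagnesium bromide, C=CC[Mg]Br
Why: Grignard addition to a Weinreb amide stops at the chelated tetrahedral adduct, so the β,γ-unsaturated ketone should appear only on cold buffered work-up, and trisubstituted epoxides do not react with the reagent at −78 °C.

Step 4
Reactants: 5 diepoxy allyl ketone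
Product: 6 triethyl({(3Z)-1-[(2S,3S)-3-{2-[(2S)-3,3-dimethyloxiran-2-yl]ethyl}-3-methyloxiran-2-yl]hexa-3,5-dien-3-yl}oxy)silane
Conditions: LiN(SiMe3)2, THF, −78 °C; then Et3SiCl, DMPU, −78 → −40 °C; aq. NaHCO3/pentane work-up
Reagents that add atoms: chlorotriethylsilane, CC[Si](Cl)(CC)CC
Why: The C11 methylene between carbonyl and vinyl group is by far the most acidic site, so deprotonation should give the extended dienolate, which is O-silylated (regioselective enolate silylation) with the vinyl group cis to the siloxy group, away from the C9 chain.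

Step 5
Reactants: 6 diepoxy (Z)-silyl dienol ether
Product: 7 (3S,5aS,6S,9aS)-6-ethenyl-2,2,5a-trimethyl-3-(triethylsilyloxy)octahydro-1-benzoxepin-7(2H)-one
Conditions: Et3SiOTf (0.5 equiv), 2,6-di-tert-butyl-4-methylpyridine, CH2Cl2, −78 °C; Et3N quench
Reagents that add atoms: none
Why: In this Lewis-acid-promoted epoxide-opening oxa/carbacyclization cascade (a known enol-silane-terminated diepoxide cyclization), silylation of the terminal epoxide lets the internal epoxide oxygen attack tertiary C2 to close the oxepane, and the α-carbon C11 of the dienol ether (γ-attack would need an eight-membered ring) then opens the epoxonium ion anti at tertiary C6 through a chair, so that the trans-fused bicycle should form with C3 and C7 retained, C6 inverted and the C11 vinyl group equatorial from the (Z) enol ether, the silyl group being relayed from the enol oxygen to O3.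

Step 6
Reactants: 7 bicyclic vinyl ketone
Product: 8 (3S,5aS,6S,7R,9aS)-6-ethenyl-2,2,5a,7-tetramethyl-3-(triethylsilyloxy)decahydro-1-benzoxepin-7-ol
Conditions: MeLi, CeCl3 (anhydrous), THF, −78 °C; aq. NH4Cl
Reagents that add atoms: methyllithium, [Li]C
Why: Organocerium 1,2-addition suppresses enolisation of the β,γ-unsaturated ketone, and the axial angular methyl group on C6 blocks the axial trajectory, so methyl should enter equatorially and leave the C10 hydroxyl axial, cis to that methyl (10R).

**Eastern fragment**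

Step 7
Reactants: 9 2-methylcyclohexane-1,3-dione; 10 acrolein
Product: 11 3-(1-methyl-2,6-dioxocyclohexyl)propanal
Conditions: H2O, rt
Reagents that add atoms: none
Why: Michael addition of the enolised 1,3-dione to acrolein should give C-alkylation at C2 and thus the quaternary carbon C19, still prochiral.

Step 8
Reactants: 11 3-(1-methyl-2,6-dioxocyclohexyl)propanal
Product: 12 2-methyl-2-(4-methylpent-3-en-1-yl)cyclohexane-1,3-dione
Conditions: iPrPPh3I, n-BuLi, THF, 0 °C; then 11, −78 → 0 °C
Reagents that add atoms: isopropyltriphenylphosphonium iodide, CC(C)[P+](c1ccccc1)(c1ccccc1)c1ccccc1.[I-]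
Why: In this Wittig olefination the non-stabilised ylide should react with the aldehyde much faster than with the two ketones flanking the quaternary carbon, and the trisubstituted alkene formed has no geometry to control.

Step 9
Reactants: 12 2-methyl-2-(4-methylpent-3-en-1-yl)cyclohexane-1,3-dione
Product: 13 (2R,3R)-3-hydroxy-2-methyl-2-(4-methylpent-3-en-1-yl)cyclohexan-1-one
Conditions: (S)-2-methyl-CBS-oxazaborolidine (0.2 equiv), catecholborane, toluene, −78 → −40 °C
Reagents that add atoms: none
Why: Corey–Bakshi–Shibata reduction desymmetrises the dione, the (S)-catalyst treating the quaternary carbon as the large group to give the (R)-carbinol at C18, while hydride enters anti to the larger homoprenyl chain so that OH ends up cis to it and C19 is fixed (the minor diastereomer is removed by chromatography); catecholborane does not hydroborate the alkene at this temperature.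

Step 10
Reactants: 13 (2R,3R)-hydroxy ketone
Product: 14 (2R,3R)-2-methyl-2-(4-methylpent-3-en-1-yl)-3-(triethylsilyloxy)cyclohexan-1-one
Conditions: Et3SiCl, imidazole, DMF, rt
Reagents that add atoms: chlorotriethylsilane, CC[Si](Cl)(CC)CC
Why: Silylation of the secondary alcohol should give an ether that survives enolate chemistry and cross-coupling and is removable by fluoride at the end.

Step 11
Reactants: 14 silyloxy ketone
Product: 15 (2R,3R)-2,6-dimethyl-2-(4-methylpent-3-en-1-yl)-3-(triethylsilyloxy)cyclohexan-1-one (both C6 epimers)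
Conditions: LiN(iPr)2, THF, −78 °C; then MeI, DMPU, −78 → −20 °C
Reagents that add atoms: iodomethane, CI
Why: In this enolate alkylation the ketone can enolise only towards C15 because C19 is quaternary, and the configuration at C15 is irrelevant since that carbon becomes sp2 in step 12.

Step 12
Reactants: 15 methylated ketone
Product: 16 (5R,6R)-2,6-dimethyl-6-(4-methylpent-3-en-1-yl)-5-(triethylsilyloxy)cyclohex-1-en-1-yl trifluoromethanesulfonate
Conditions: KN(SiMe3)2, THF, −78 → 0 °C; then PhNTf2, −78 °C → rt
Reagents that add atoms: N-phenylbis(trifluoromethanesulfonimide), FC(F)(F)S(=O)(=O)N(c1ccccc1)S(=O)(=O)C(F)(F)F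
Why: Removal of the only α-hydrogen and O-sulfonylation of the potassium enolate (enol triflate formation) should give the tetrasubstituted C14=C15 enol triflate as the sole regioisomer, both C15 epimers converging.

Step 13
Reactants: 16 enol triflate
Product: 17 (5R,6R)-6-{2-[(2R)-3,3-dimethyloxiran-2-yl]ethyl}-2,6-dimethyl-5-(triethylsilyloxy)cyclohex-1-en-1-yl trifluoromethanesulfonate
Conditions: D-fructose-derived Shi ketone (0.3 equiv), Oxone (2KHSO5·KHSO4·K2SO4), K2CO3, Bu4NHSO4, Na2B4O7/Na2EDTA buffer, MeCN–CH2(OMe)2, 0 °C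
Reagents that add atoms: potassium peroxymonosulfate (active part of Oxone), [K+].[O-]S(=O)(=O)OO
Why: Shi epoxidation should touch only the electron-rich trisubstituted alkene (the enol triflate is electron-poor) and set C22 as (R) under reagent control.

**Union and end game**

Step 14
Reactants: 8 vinyl perhydrobenzoxepine; 17 epoxy enol triflate
Product: 19 C13–C14-coupled (22R)-22,23-epoxide bearing 3-O-TES and 18-O-TES groups and a free 10-OH, via B-alkyl-9-BBN borane 18 (not isolated)
Conditions: 8, 9-BBN dimer, THF, rt → 40 °C; then 3 M aq. Cs2CO3; then 17, PdCl2(dppf)·CH2Cl2 (10 mol %), AsPh3, DMF, 50 °C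
Reagents that add atoms: none
Why: 9-BBN adds across the only C=C of 8, the monosubstituted C12=C13 vinyl group, with boron on terminal C13; aqueous Cs2CO3 then forms the hydroxyborate, zerovalent palladium inserts into the C14–OTf bond of 17, the primary alkyl group passes from boron to palladium, and reductive elimination forms C13–C14. The closest known reaction type is the B-alkyl Suzuki–Miyaura coupling of 9-BBN-derived primary alkylboranes with hindered cycloalkenyl triflates such as 2,6,6-trimethylcyclohexenyl triflate. No ring is closed in this step. No stereocentre is formed or touched: the five western and three eastern stereocentres arrive intact, and the position of the tetrasubstituted C14=C15 alkene is locked in the triflate because quaternary C19 left C15 as the only enolisable side. The step needs anti-Markovnikov hydroboration (secured by the bulk of 9-BBN at the neopentyl-like vinyl group), selectivity for the C–OTf bond beside an epoxide, two silyl ethers and a free tertiary alcohol (all inert to borane, carbonate and palladium), and transmetalation that outruns β-hydride elimination and triflate hydrolysis (bidentate dppf, AsPh3 co-ligand, excess borane).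

Step 15
Reactants: 19 coupled epoxide
Product: 20 coupled (22R)-allylic alcohol: 3,18-bis-O-triethylsilyl ether of the 22-hydroxy analogue of the target with inverted C22, (3S,6S,7S,10R,11S,18R,19S,22R)
Conditions: Et2AlCl, Li(tmp) [lithium 2,2,6,6-tetramethylpiperidide; gives Et2Al(tmp)], toluene, 0 °C; then 19, 0 °C → rt; Rochelle salt work-up
Reagents that add atoms: none
Why: In this aluminium-amide-mediated epoxide-to-allylic-alcohol isomerisation the amide bound to the epoxide oxygen removes a proton from a C23 methyl group in a cyclic syn-elimination that breaks only the tertiary C23–O bond, so the isopropenyl carbinol should form with the C22–O bond and its (R) configuration retained.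

Step 16
Reactants: 20 coupled (22R)-allylic alcohol
Product: 22 3,18-bis-O-triethylsilyl ether of the target with the (22S)-hydroperoxide in place, via allylic methanesulfonate 21 (not isolated)
Conditions: Ms2O, Et3N, CH2Cl2, −20 °C; solvent exchange; then 50 % aq. H2O2 (excess), KOH, THF–MeOH, 0 °C
Reagents that add atoms: hydrogen peroxide, OO
Why: Sulfonylation of the only accessible hydroxyl (the axial tertiary C10–OH does not react) followed by SN2 displacement with the α-effect nucleophile HOO− (perhydrolysis of a secondary alkyl methanesulfonate) should invert C22 from R to S, oxygen nucleophiles attacking 1-alkylallyl sulfonates at the α-carbon and not at the terminal methylene.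

Step 17
Reactants: 22 bis-silyl hydroperoxide
Product: 23 CNP0271099.3 (target)
Conditions: HF·pyridine, pyridine, THF, 0 °C → rt
Reagents that add atoms: none
Why: Fluoride-mediated cleavage of the two secondary triethylsilyl ethers under buffered, non-reducing and non-basic conditions should leave the allylic hydroperoxide, the tertiary alcohol and the tetrasubstituted alkene untouched.

**Compound list**

1 | geranyl bromide [(2E)-1-bromo-3,7-dimethylocta-2,6-diene] | CC(C)=CCC/C(C)=C/CBr | starting material
2 | N-methoxy-N-methylacetamide | CC(=O)N(C)OC | starting material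
3 | (4E)-N-methoxy-N,5,9-trimethyldeca-4,8-dienamide | CC(C)=CCC/C(C)=C/CCC(=O)N(C)OC | intermediate
4 | 3-[(2S,3S)-3-{2-[(2S)-3,3-dimethyloxiran-2-yl]ethyl}-3-methyloxiran-2-yl]-N-methoxy-N-methylpropanamide | CC1(C)O[C@H]1CC[C@]1(C)O[C@H]1CCC(=O)N(C)OC | intermediate
5 | 1-[(2S,3S)-3-{2-[(2S)-3,3-dimethyloxiran-2-yl]ethyl}-3-methyloxiran-2-yl]hex-5-en-3-one | CC1(C)O[C@H]1CC[C@]1(C)O[C@H]1CCC(=O)CC=C | intermediate
6 | triethyl({(3Z)-1-[(2S,3S)-3-{2-[(2S)-3,3-dimethyloxiran-2-yl]ethyl}-3-methyloxiran-2-yl]hexa-3,5-dien-3-yl}oxy)silane | CC1(C)O[C@H]1CC[C@]1(C)O[C@H]1CC/C(O[Si](CC)(CC)CC)=C/C=C | intermediate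
7 | (3S,5aS,6S,9aS)-6-ethenyl-2,2,5a-trimethyl-3-(triethylsilyloxy)octahydro-1-benzoxepin-7(2H)-one | C=C[C@H]1[C@]2(C)CC[C@H](O[Si](CC)(CC)CC)C(C)(C)O[C@H]2CCC1=O | intermediate
8 | (3S,5aS,6S,7R,9aS)-6-ethenyl-2,2,5a,7-tetramethyl-3-(triethylsilyloxy)decahydro-1-benzoxepin-7-ol | C=C[C@H]1[C@]2(C)CC[C@H](O[Si](CC)(CC)CC)C(C)(C)O[C@H]2CC[C@@]1(C)O | intermediate
9 | 2-methylcyclohexane-1,3-dione | CC1C(=O)CCCC1=O | starting material
10 | acrolein | C=CC=O | starting material
11 | 3-(1-methyl-2,6-dioxocyclohexyl)propanal | CC1(CCC=O)C(=O)CCCC1=O | intermediate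
12 | 2-methyl-2-(4-methylpent-3-en-1-yl)cyclohexane-1,3-dione | CC(C)=CCCC1(C)C(=O)CCCC1=O | intermediate
13 | (2R,3R)-3-hydroxy-2-methyl-2-(4-methylpent-3-en-1-yl)cyclohexan-1-one | CC(C)=CCC[C@@]1(C)C(=O)CCC[C@H]1O | intermediate
14 | (2R,3R)-2-methyl-2-(4-methylpent-3-en-1-yl)-3-(triethylsilyloxy)cyclohexan-1-one | CC(C)=CCC[C@@]1(C)C(=O)CCC[C@H]1O[Si](CC)(CC)CC | intermediate
15 | (2R,3R)-2,6-dimethyl-2-(4-methylpent-3-en-1-yl)-3-(triethylsilyloxy)cyclohexan-1-one (both C6 epimers) | CC(C)=CCC[C@@]1(C)C(=O)C(C)CC[C@H]1O[Si](CC)(CC)CC | intermediate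
16 | (5R,6R)-2,6-dimethyl-6-(4-methylpent-3-en-1-yl)-5-(triethylsilyloxy)cyclohex-1-en-1-yl trifluoromethanesulfonate | CC(C)=CCC[C@@]1(C)C(OS(=O)(=O)C(F)(F)F)=C(C)CC[C@H]1O[Si](CC)(CC)CC | intermediate
17 | (5R,6R)-6-{2-[(2R)-3,3-dimethyloxiran-2-yl]ethyl}-2,6-dimethyl-5-(triethylsilyloxy)cyclohex-1-en-1-yl trifluoromethanesulfonate | CC1(C)O[C@@H]1CC[C@@]1(C)C(OS(=O)(=O)C(F)(F)F)=C(C)CC[C@H]1O[Si](CC)(CC)CC | intermediate
18 | B-alkyl-9-BBN borane: 9-{2-[(3S,5aS,6S,7R,9aS)-7-hydroxy-2,2,5a,7-tetramethyl-3-(triethylsilyloxy)decahydro-1-benzoxepin-6-yl]ethyl}-9-borabicyclo[3.3.1]nonane | C12CCCC(CCC1)B2CC[C@H]1[C@]2(C)CC[C@H](O[Si](CC)(CC)CC)C(C)(C)O[C@H]2CC[C@@]1(C)O | intermediate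
19 | coupled epoxide: C13–C14-linked skeleton with (22R)-22,23-epoxide, 3-O-TES, 18-O-TES and free 10-OH, (3S,6S,7S,10R,11S,18R,19S,22R) | CC1(C)O[C@@H]1CC[C@@]1(C)C(CC[C@H]2[C@]3(C)CC[C@H](O[Si](CC)(CC)CC)C(C)(C)O[C@H]3CC[C@@]2(C)O)=C(C)CC[C@H]1O[Si](CC)(CC)CC | intermediate
20 | coupled (22R)-allylic alcohol: 3,18-bis-O-TES ether carrying OH in place of OOH at C22 with inverted configuration, (3S,6S,7S,10R,11S,18R,19S,22R) | C=C(C)[C@@H](CC[C@@]1(C)C(CC[C@H]2[C@]3(C)CC[C@H](O[Si](CC)(CC)CC)C(C)(C)O[C@H]3CC[C@@]2(C)O)=C(C)CC[C@H]1O[Si](CC)(CC)CC)O | intermediate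
21 | (22R)-methanesulfonate of 20 | C=C(C)[C@@H](CC[C@@]1(C)C(CC[C@H]2[C@]3(C)CC[C@H](O[Si](CC)(CC)CC)C(C)(C)O[C@H]3CC[C@@]2(C)O)=C(C)CC[C@H]1O[Si](CC)(CC)CC)OS(C)(=O)=O | intermediate
22 | 3,18-bis-O-triethylsilyl ether of the target, (22S)-hydroperoxide | C=C(C)[C@H](CC[C@@]1(C)C(CC[C@H]2[C@]3(C)CC[C@H](O[Si](CC)(CC)CC)C(C)(C)O[C@H]3CC[C@@]2(C)O)=C(C)CC[C@H]1O[Si](CC)(CC)CC)OO | intermediate
23 | CNP0271099.3, (3S,6S,7S,10R,11S,18R,19S,22S) | C=C(C)[C@H](CC[C@@]1(C)C(CC[C@H]2[C@]3(C)CC[C@H](O)C(C)(C)O[C@H]3CC[C@@]2(C)O)=C(C)CC[C@H]1O)OO | target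

**Step count and risks**

Total step count: 17 (western fragment 6, eastern fragment 7, union and end game 4).
Longest linear sequence: 11 steps (steps 7–17).

The three steps most likely to fail:

Step 5 (cascade). What may go wrong: ionisation of the acid-labile dienol ether or attack through its γ-carbon, opening of the internal epoxide before the terminal one (stopping after one ring), drift of the β,γ-unsaturated ketone into conjugation, and transfer of a mixed enol ether geometry into a C11 epimer mixture. Fallback, from 4 back to 8: vinylmagnesium bromide (THF, −78 °C, cold citrate-buffered quench) would convert 4 into the diepoxy vinyl ketone F1. Copper-catalysed conjugate addition of vinylmagnesium bromide (CuBr·SMe2, Et3SiCl, THF, −78 °C) would give the regiodefined triethylsilyl enol ether F2, in which C11 carries an allyl group. The same Et3SiOTf-promoted cascade, now ended by a simple enol silane, would give the 6-allyl ketone F3, whose C11 centre can be equilibrated to the equatorial epimer (NaOMe, MeOH) without risk of conjugation. MeLi/CeCl3 would give the tertiary alcohol F4, RuHCl(CO)(PPh3)3 (toluene, 80 °C) would move the terminal alkene to give the (E)-propenyl compound F5, and ethenolysis (ethylene, second-generation Hoveyda–Grubbs catalyst, CH2Cl2) would trim F5 to 8.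

Step 14 (key coupling). What may go wrong: slow oxidative addition and slow boron-to-palladium transfer at the doubly flanked C14, so that hydrolysis of the triflate by the aqueous base, protodeboronation or β-hydride elimination win. Fallback, from 8 back to 19: oxidation of borane 18 (NaOH, H2O2) would give the primary alcohol F6, iodination (I2, PPh3, imidazole) the primary iodide F7, and zinc insertion (Zn dust, LiCl, THF, 40 °C) the alkylzinc iodide F8. Base-free Negishi coupling of F8 with 17 (Pd(OAc)2, SPhos, THF–NMP, rt → 50 °C) would give 19, since zinc passes on the alkyl group without aqueous base and faster than boron.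

Step 16 (perhydrolysis). What may go wrong: ionisation of the secondary allylic methanesulfonate (loss of configuration, methanolysis), attack at the terminal methylene (SN2′), elimination to the diene, and a second alkylation of the product to a dialkyl peroxide. Fallback, from 20 back to 23: 21 would be displaced in DMF at 0 °C by the caesium salt of 2-methoxyprop-2-yl hydroperoxide (CsOH·H2O), a mono-protected, non-aqueous peroxide nucleophile that cannot be alkylated twice, to give the peroxyketal F9 with inversion at C22. One acidic operation (HF·pyridine, wet THF, 0 °C → rt) would then remove the ketal and both silyl ethers to give 23 directly.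

Further compounds
F1 | step 5 | 5-[(2S,3S)-3-{2-[(2S)-3,3-dimethyloxiran-2-yl]ethyl}-3-methyloxiran-2-yl]pent-1-en-3-one | CC1(C)O[C@H]1CC[C@]1(C)O[C@H]1CCC(=O)C=C
F2 | step 5 | triethyl({1-[(2S,3S)-3-{2-[(2S)-3,3-dimethyloxiran-2-yl]ethyl}-3-methyloxiran-2-yl]hepta-3,6-dien-3-yl}oxy)silane (enol ether geometry mixed) | CC1(C)O[C@H]1CC[C@]1(C)O[C@H]1CCC(O[Si](CC)(CC)CC)=CCC=C
F3 | step 5 | (3S,5aS,6S,9aS)-2,2,5a-trimethyl-6-(prop-2-en-1-yl)-3-(triethylsilyloxy)octahydro-1-benzoxepin-7(2H)-one | C=CC[C@H]1[C@]2(C)CC[C@H](O[Si](CC)(CC)CC)C(C)(C)O[C@H]2CCC1=O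
F4 | step 5 | (3S,5aS,6S,7R,9aS)-2,2,5a,7-tetramethyl-6-(prop-2-en-1-yl)-3-(triethylsilyloxy)decahydro-1-benzoxepin-7-ol | C=CC[C@H]1[C@]2(C)CC[C@H](O[Si](CC)(CC)CC)C(C)(C)O[C@H]2CC[C@@]1(C)O
F5 | step 5 | (3S,5aS,6S,7R,9aS)-2,2,5a,7-tetramethyl-6-[(1E)-prop-1-en-1-yl]-3-(triethylsilyloxy)decahydro-1-benzoxepin-7-ol | C/C=C/[C@H]1[C@]2(C)CC[C@H](O[Si](CC)(CC)CC)C(C)(C)O[C@H]2CC[C@@]1(C)O
F6 | step 14 | (3S,5aS,6S,7R,9aS)-6-(2-hydroxyethyl)-2,2,5a,7-tetramethyl-3-(triethylsilyloxy)decahydro-1-benzoxepin-7-ol | OCC[C@H]1[C@]2(C)CC[C@H](O[Si](CC)(CC)CC)C(C)(C)O[C@H]2CC[C@@]1(C)O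
F7 | step 14 | (3S,5aS,6S,7R,9aS)-6-(2-iodoethyl)-2,2,5a,7-tetramethyl-3-(triethylsilyloxy)decahydro-1-benzoxepin-7-ol | ICC[C@H]1[C@]2(C)CC[C@H](O[Si](CC)(CC)CC)C(C)(C)O[C@H]2CC[C@@]1(C)O
F8 | step 14 | {2-[(3S,5aS,6S,7R,9aS)-7-hydroxy-2,2,5a,7-tetramethyl-3-(triethylsilyloxy)decahydro-1-benzoxepin-6-yl]ethyl}zinc iodide | I[Zn]CC[C@H]1[C@]2(C)CC[C@H](O[Si](CC)(CC)CC)C(C)(C)O[C@H]2CC[C@@]1(C)O
F9 | step 16 | (22S)-2-methoxyprop-2-yl peroxyketal of 22 (3,18-bis-O-TES) | C=C(C)[C@H](CC[C@@]1(C)C(CC[C@H]2[C@]3(C)CC[C@H](O[Si](CC)(CC)CC)C(C)(C)O[C@H]3CC[C@@]2(C)O)=C(C)CC[C@H]1O[Si](CC)(CC)CC)OOC(C)(C)OC
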